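## Retrosynthetic overview

1. Target ⇐ peracid epoxidation of the 4,5-alkene of a 10-membered 4,7(11)-dien-12,6-olide (epoxide ring formed last).
2. Dienolide ⇐ closure of the C6–C7 bond (the bond a germacrene cyclase makes) by NiCl2/CrCl2 alkenylation of a C6 enal with a C7 alkenyl iodide; the new C6 alkoxide then lactonises on C12 in the same flask (carbocycle, then butenolide).
3. Open-chain iodo-enal ⇐ Rh-catalysed conjugate addition of a C4–C6 alkenylboronate to a vinyl ketone ⇐ anti-aldol (C9–C10) of a C5 vinyl ketone with a C8–C13 aldehyde.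
4. Aldehyde ⇐ alkoxide-directed iodo-hydroxymethylation of a γ-hydroxy ynoate (sets C7–I, C13 and the alkene geometry) ⇐ asymmetric alkynylation (sets C8).

Assumption: the SMILES is read as the absolute configuration 4R,5R,6S,8R,9R,10S in germacrane numbering (C1 ketone, C4–C5 epoxide, C6 lactone CH–O, C7=C11, C8 methacrylate, C9 OH, C10 CHMe, C12 lactone C=O, C13 CH2OAc, C14/C15 methyls on C10/C4), and 2,2-dimethoxyacetaldehyde is used water-free after drying its commercial aqueous solution.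

## Route

Step 1
Reactants: 1 2,2-dimethoxyacetaldehyde; 2 methyl propiolate
Product: 3 methyl (4R)-4-hydroxy-5,5-dimethoxypent-2-ynoate
Conditions: Me2Zn (3 equiv), (R,R)-ProPhenol [2,6-bis{[(2R)-2-(hydroxydiphenylmethyl)pyrrolidin-1-yl]methyl}-4-methylphenol, 20 mol %], Ph3PO (40 mol %), toluene, 0–4 °C; aq. NH4Cl
Reagents that add atoms: none
Why: Dinuclear zinc–ProPhenol catalysed asymmetric alkynylation of an aldehyde (Trost type), in which the chiral dizinc catalyst delivers the propiolate to one aldehyde face and sets C8 as R (sense checked by Mosher ester analysis, the antipodal ligand being used if it is opposite).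

Step 2
Reactants: 3 methyl (4R)-4-hydroxy-5,5-dimethoxypent-2-ynoate
Product: 6 methyl (2Z,4S)-4-hydroxy-2-(hydroxymethyl)-3-iodo-5,5-dimethoxypent-2-enoate, via chloromagnesium alkoxide 4 (not isolated), via magnesium iodoallenolate 5 (not isolated)
Conditions: i-PrMgCl (1.0 equiv), CH2Cl2/THF, −78 °C; MgI2 (1.5 equiv), CH2O (gas from cracked paraformaldehyde, excess), −78 → 0 °C; aq. NH4Cl
Reagents that add atoms: magnesium diiodide [Mg+2].[I-].[I-]; formaldehyde C=O
Why: Proposed new method: iodide adds in conjugate fashion to the magnesium-activated ynoate and allenolate 5 is hydroxymethylated at C11 in the plane of the C7 substituents, formaldehyde bound to the C8 alkoxide–magnesium being delivered from the C8 side so that CH2OH ends cis to C8 and iodine cis to CO2Me (2Z, the geometry needed for the later lactonisation), C8 being untouched (R→S is only a priority change) and any 2E isomer lactonising onto O8 and being removed; the closest known reaction is the MgI2-promoted iodo-aldol (β-iodo Baylis–Hillman) coupling of propiolates or ynones with aldehydes, which gives (Z)-β-iodo-α-(hydroxyalkyl)acrylates.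

Step 3
Reactants: 6 methyl (2Z,4S)-4-hydroxy-2-(hydroxymethyl)-3-iodo-5,5-dimethoxypent-2-enoate
Product: 8 methyl (2Z,4S)-2-(acetoxymethyl)-3-iodo-5,5-dimethoxy-4-(methacryloyloxy)pent-2-enoate, via monoacetate 7 (not isolated)
Conditions: AcCl (1.05 equiv), 2,4,6-collidine, CH2Cl2, −78 °C; then methacrylic anhydride (1.5 equiv), Et3N, 4-(dimethylamino)pyridine (10 mol %), 0 °C → rt
Reagents that add atoms: acetyl chloride CC(=O)Cl; methacrylic anhydride C=C(C)C(=O)OC(=O)C(C)=C
Why: Two chemoselective O-acylations in one pot (acid chloride/collidine acylates only the primary allylic OH at low temperature, then nucleophile-catalysed anhydride acylation esterifies the hindered secondary OH), which places the C13 acetate and the C8 methacrylate before the C9 hydroxyl exists; no stereocenter is touched.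

Step 4
Reactants: 8 methyl (2Z,4S)-2-(acetoxymethyl)-3-iodo-5,5-dimethoxy-4-(methacryloyloxy)pent-2-enoate
Product: 9 methyl (2Z,4S)-2-(acetoxymethyl)-3-iodo-4-(methacryloyloxy)-5-oxopent-2-enoate
Conditions: TFA/H2O (9:1), CHCl3, 0 °C → rt; toluene azeotrope, used crude
Reagents that add atoms: water O
Why: Acid-catalysed acetal hydrolysis, to which the esters and the alkenyl iodide are inert, and under which the α-acyloxy aldehyde keeps its C8 configuration.

Step 5
Reactants: 10 ethyl vinyl ketone (pent-1-en-3-one); 9 methyl (2Z,4S)-2-(acetoxymethyl)-3-iodo-4-(methacryloyloxy)-5-oxopent-2-enoate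
Product: 12 methyl (2Z,4S,5R,6S)-2-(acetoxymethyl)-5-hydroxy-3-iodo-4-(methacryloyloxy)-6-methyl-7-oxonona-2,8-dienoate, via (E)-enol dicyclohexylborinate 11 (not isolated)
Conditions: 10 (1.5 equiv), Cy2BCl (1.6 equiv), Et3N (1.8 equiv), Et2O, −78 → −40 °C; 9, −78 → −20 °C; MeOH, pH 7 buffer, 30% H2O2, 0 °C
Reagents that add atoms: none
Why: Boron-mediated anti-aldol reaction (Brown/Paterson E-enol dicyclohexylborinate, Zimmerman–Traxler chair): the ketone can enolise only on its ethyl side, the E-enolate gives the 9,10-anti relationship, and attack anti to the bulky tetrasubstituted iodoalkenyl group (Felkin sense with that group as the large substituent, E-enol borinates not following the usual 3,4-anti preference of α-oxygenated aldehydes) gives the 8,9-syn isomer, that is C9 R and C10 S.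

Step 6
Reactants: 13 but-2-yn-1-ol
Product: 14 (2Z)-3-(4,4,5,5-tetramethyl-1,3,2-dioxaborolan-2-yl)but-2-en-1-ol
Conditions: B2pin2 (1.1 equiv), CuCl (5 mol %), 1,3-bis(2,4,6-trimethylphenyl)imidazolinium chloride (5 mol %), NaOt-Bu (10 mol %), MeOH (2 equiv), THF, rt
Reagents that add atoms: bis(pinacolato)diboron CC1(C)OB(OC1(C)C)B1OC(C)(C)C(C)(C)O1
Why: Copper-catalysed formal hydroboration (syn borylcupration, then protonolysis by methanol) puts boron on the alkyne carbon remote from the carbinol and H cis to it, which fixes the geometry (methyl cis to CH2OH) that becomes the 4E alkene.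

Step 7
Reactants: 12 methyl (2Z,4S,5R,6S)-2-(acetoxymethyl)-5-hydroxy-3-iodo-4-(methacryloyloxy)-6-methyl-7-oxonona-2,8-dienoate; 14 (2Z)-3-(4,4,5,5-tetramethyl-1,3,2-dioxaborolan-2-yl)but-2-en-1-ol
Product: 15 methyl (2Z,4S,5R,6S,10E)-2-(acetoxymethyl)-5,12-dihydroxy-3-iodo-4-(methacryloyloxy)-6,10-dimethyl-7-oxododeca-2,10-dienoate
Conditions: [Rh(OH)(cod)]2 (3 mol %, cod = cycloocta-1,5-diene), 1,4-dioxane/H2O (10:1), 30 °C
Reagents that add atoms: none
Why: Rhodium-catalysed conjugate addition of an alkenylboron reagent (Hayashi–Miyaura): transmetalation with retention of alkene geometry, insertion of the unhindered vinyl ketone (far more reactive than the α-substituted methacrylate or the tetrasubstituted iodoacrylate) and protonolysis by water, under base-free conditions that leave the β-hydroxy ketone, the esters and the C–I bond alone; no new stereocenter.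

Step 8
Reactants: 15 methyl (2Z,4S,5R,6S,10E)-2-(acetoxymethyl)-5,12-dihydroxy-3-iodo-4-(methacryloyloxy)-6,10-dimethyl-7-oxododeca-2,10-dienoate
Product: 16 methyl (2Z,4S,5R,6S)-2-(acetoxymethyl)-5-hydroxy-6-{2-[(3E)-5-hydroxy-3-methylpent-3-en-1-yl]-1,3-dioxolan-2-yl}-3-iodo-4-(methacryloyloxy)hept-2-enoate
Conditions: Me3SiOCH2CH2OSiMe3 (2 equiv), Me3SiOTf (5 mol %), CH2Cl2, −78 → −30 °C; aq. NaHCO3
Reagents that add atoms: 1,2-bis(trimethylsilyloxy)ethane C[Si](C)(C)OCCO[Si](C)(C)C
Why: Noyori ketalisation at low temperature masks the C1 ketone without epimerising C10, because a free C1 ketone would sit five atoms from C7 and could trap the alkenylchromium of step 10 in a five-membered ring closure.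

Step 9
Reactants: 16 methyl (2Z,4S,5R,6S)-2-(acetoxymethyl)-5-hydroxy-6-{2-[(3E)-5-hydroxy-3-methylpent-3-en-1-yl]-1,3-dioxolan-2-yl}-3-iodo-4-(methacryloyloxy)hept-2-enoate
Product: 17 methyl (2Z,4S,5R,6S)-2-(acetoxymethyl)-5-hydroxy-3-iodo-4-(methacryloyloxy)-6-{2-[(3E)-3-methyl-5-oxopent-3-en-1-yl]-1,3-dioxolan-2-yl}hept-2-enoate
Conditions: MnO2 (15 equiv), CH2Cl2, rt
Reagents that add atoms: none
Why: Chemoselective allylic oxidation with MnO2: only the primary allylic alcohol is oxidised, the secondary C9 hydroxyl is not, and the E geometry is kept.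

Step 10
Reactants: 17 methyl (2Z,4S,5R,6S)-2-(acetoxymethyl)-5-hydroxy-3-iodo-4-(methacryloyloxy)-6-{2-[(3E)-3-methyl-5-oxopent-3-en-1-yl]-1,3-dioxolan-2-yl}hept-2-enoate
Product: 20 (4E,6R,8R,9R,10S)-13-acetoxy-9-hydroxy-8-(methacryloyloxy)-1-oxogermacra-4,7(11)-dien-12,6-olide, via seco hydroxy ester 18 (not isolated), via ketal lactone 19 (not isolated)
Conditions: CrCl2 (8 equiv), NiCl2 (2 mol % of Cr), DMSO, 2 mM (syringe pump, 12 h), rt; aq. NH4Cl; crude in acetone/H2O (10:1), pyridinium p-toluenesulfonate (20 mol %), 40 °C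
Reagents that add atoms: water O
Why: Intramolecular Nozaki–Hiyama–Kishi reaction: zerovalent nickel inserts into the C7–I bond, transmetalation gives a trivalent alkenylchromium that adds 1,2 to the enal (ketal, esters and free OH are inert) and closes the 10-membered ring at C6–C7, the C6 chromium alkoxide, held cis to CO2Me, then closes the butenolide with loss of methanol and mild acid frees the C1 ketone; C6 is set in the ring-closing transition state, where C8–H eclipses C13 (allylic strain) and C5 and C9 leave the planar C7 centre on opposite faces as in natural 12,6-olides, giving 6R (the same spatial arrangement as 6S in the epoxide).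

Step 11
Reactants: 20 (4E,6R,8R,9R,10S)-13-acetoxy-9-hydroxy-8-(methacryloyloxy)-1-oxogermacra-4,7(11)-dien-12,6-olide
Product: 21 (4R,5R,6S,8R,9R,10S)-13-acetoxy-4,5-epoxy-9-hydroxy-8-(methacryloyloxy)-1-oxogermacr-7(11)-en-12,6-olide (CNP0185951.1)
Conditions: 3-chloroperbenzoic acid (1.1 equiv), NaHCO3, CH2Cl2, 0 °C
Reagents that add atoms: 3-chloroperbenzoic acid O=C(OO)c1cccc(Cl)c1
Why: Prilezhaev epoxidation: only the electron-rich trisubstituted 4,5-alkene reacts (methacrylate and butenolide alkenes are electron-poor), and with H6 eclipsing the C15 methyl (allylic strain) the ring body shields one face so the peracid adds to the outer face syn to O6, which gives the 4R,5R epoxide (the parthenolide-type 4α,5β arrangement).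

## Compound list

1 | 2,2-dimethoxyacetaldehyde | COC(OC)C=O | starting material
2 | methyl propiolate | C#CC(=O)OC | starting material
3 | methyl (4R)-4-hydroxy-5,5-dimethoxypent-2-ynoate | COC(OC)[C@H](O)C#CC(=O)OC | intermediate
4 | chloromagnesium alkoxide of 3 (not isolated) | COC(OC)[C@H](O[Mg]Cl)C#CC(=O)OC | intermediate
5 | magnesium iodoallenolate, iodine on C7, O–MgI ketene acetal, C8–OMgCl (not isolated) | COC(OC)[C@H](O[Mg]Cl)C(I)=C=C(OC)O[Mg]I | intermediate
6 | methyl (2Z,4S)-4-hydroxy-2-(hydroxymethyl)-3-iodo-5,5-dimethoxypent-2-enoate | COC(OC)[C@H](O)/C(I)=C(\CO)C(=O)OC | intermediate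
7 | methyl (2Z,4S)-2-(acetoxymethyl)-4-hydroxy-3-iodo-5,5-dimethoxypent-2-enoate (not isolated) | COC(OC)[C@H](O)/C(I)=C(\COC(C)=O)C(=O)OC | intermediate
8 | methyl (2Z,4S)-2-(acetoxymethyl)-3-iodo-5,5-dimethoxy-4-(methacryloyloxy)pent-2-enoate | COC(OC)[C@H](OC(=O)C(C)=C)/C(I)=C(\COC(C)=O)C(=O)OC | intermediate
9 | methyl (2Z,4S)-2-(acetoxymethyl)-3-iodo-4-(methacryloyloxy)-5-oxopent-2-enoate | O=C[C@H](OC(=O)C(C)=C)/C(I)=C(\COC(C)=O)C(=O)OC | intermediate
10 | ethyl vinyl ketone (pent-1-en-3-one) | C=CC(=O)CC | starting material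
11 | (E)-enol dicyclohexylborinate of 10, O and CH3 trans (not isolated) | C/C=C(/OB(C1CCCCC1)C1CCCCC1)C=C | intermediate
12 | methyl (2Z,4S,5R,6S)-2-(acetoxymethyl)-5-hydroxy-3-iodo-4-(methacryloyloxy)-6-methyl-7-oxonona-2,8-dienoate | C=CC(=O)[C@@H](C)[C@@H](O)[C@H](OC(=O)C(C)=C)/C(I)=C(\COC(C)=O)C(=O)OC | intermediate
13 | but-2-yn-1-ol | CC#CCO | starting material
14 | (2Z)-3-(4,4,5,5-tetramethyl-1,3,2-dioxaborolan-2-yl)but-2-en-1-ol | C/C(B1OC(C)(C)C(C)(C)O1)=C\CO | intermediate
15 | methyl (2Z,4S,5R,6S,10E)-2-(acetoxymethyl)-5,12-dihydroxy-3-iodo-4-(methacryloyloxy)-6,10-dimethyl-7-oxododeca-2,10-dienoate | OC/C=C(C)/CCC(=O)[C@@H](C)[C@@H](O)[C@H](OC(=O)C(C)=C)/C(I)=C(\COC(C)=O)C(=O)OC | intermediate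
16 | methyl (2Z,4S,5R,6S)-2-(acetoxymethyl)-5-hydroxy-6-{2-[(3E)-5-hydroxy-3-methylpent-3-en-1-yl]-1,3-dioxolan-2-yl}-3-iodo-4-(methacryloyloxy)hept-2-enoate | OC/C=C(C)/CCC1(OCCO1)[C@@H](C)[C@@H](O)[C@H](OC(=O)C(C)=C)/C(I)=C(\COC(C)=O)C(=O)OC | intermediate
17 | methyl (2Z,4S,5R,6S)-2-(acetoxymethyl)-5-hydroxy-3-iodo-4-(methacryloyloxy)-6-{2-[(3E)-3-methyl-5-oxopent-3-en-1-yl]-1,3-dioxolan-2-yl}hept-2-enoate | O=C/C=C(C)/CCC1(OCCO1)[C@@H](C)[C@@H](O)[C@H](OC(=O)C(C)=C)/C(I)=C(\COC(C)=O)C(=O)OC | intermediate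
18 | methyl (4E,6R,8R,9R,10S)-13-acetoxy-1,1-(ethylenedioxy)-6,9-dihydroxy-8-(methacryloyloxy)germacra-4,7(11)-dien-12-oate, C6–OH cis to CO2Me (not isolated) | C=C(C)C(=O)O[C@@H]1/C(=C(\COC(C)=O)C(=O)OC)[C@H](O)/C=C(C)/CCC2(OCCO2)[C@@H](C)[C@H]1O | intermediate
19 | (4E,6R,8R,9R,10S)-13-acetoxy-1,1-(ethylenedioxy)-9-hydroxy-8-(methacryloyloxy)germacra-4,7(11)-dien-12,6-olide (not isolated) | C=C(C)C(=O)O[C@@H]1C2=C(COC(C)=O)C(=O)O[C@@H]2/C=C(C)/CCC2(OCCO2)[C@@H](C)[C@H]1O | intermediate
20 | (4E,6R,8R,9R,10S)-13-acetoxy-9-hydroxy-8-(methacryloyloxy)-1-oxogermacra-4,7(11)-dien-12,6-olide | C=C(C)C(=O)O[C@@H]1C2=C(COC(C)=O)C(=O)O[C@@H]2/C=C(C)/CCC(=O)[C@@H](C)[C@H]1O | intermediate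
21 | (4R,5R,6S,8R,9R,10S)-13-acetoxy-4,5-epoxy-9-hydroxy-8-(methacryloyloxy)-1-oxogermacr-7(11)-en-12,6-olide | C=C(C)C(=O)O[C@@H]1C2=C(COC(C)=O)C(=O)O[C@@H]2[C@H]2O[C@]2(C)CCC(=O)[C@@H](C)[C@H]1O | target

## Step count and risks

Total step count: 11 (steps 1–11; step 6 is a one-step side branch).
Longest linear sequence: 10 (steps 1–5 and 7–11).

The three steps most likely to fail:

Step 10 (ring closure). The alkenylchromium is tetrasubstituted and ester-chelated, the enal is a weak electrophile, β-loss of the C8 carboxylate is possible, and the C6 configuration rests on a conformational argument. The fallback installs the epoxide first and cyclises onto a more electrophilic α,β-epoxy aldehyde whose neighbouring stereocentres are reagent-defined; it sets out from 16 and comes back at 21. Sharpless asymmetric epoxidation of 16 (Ti(OiPr)4, D-(−)-diisopropyl tartrate, t-BuOOH, 4 Å molecular sieves, CH2Cl2, −20 °C) gives the epoxy alcohol methyl (2Z,4S,5R,6S)-2-(acetoxymethyl)-5-hydroxy-6-(2-{2-[(2R,3R)-3-(hydroxymethyl)-2-methyloxiran-2-yl]ethyl}-1,3-dioxolan-2-yl)-3-iodo-4-(methacryloyloxy)hept-2-enoate F1. PhI(OAc)2 with catalytic 2,2,6,6-tetramethylpiperidin-1-oxyl oxidises only the primary alcohol, giving the epoxy aldehyde methyl (2Z,4S,5R,6S)-2-(acetoxymethyl)-6-(2-{2-[(2R,3S)-3-formyl-2-methyloxiran-2-yl]ethyl}-1,3-dioxolan-2-yl)-5-hydroxy-3-iodo-4-(methacryloyloxy)hept-2-enoate F2. The same CrCl2/NiCl2 cyclisation in DMSO at high dilution, in which chromium bridging the aldehyde and epoxide oxygens favours the required 5,6-syn addition, lactonises in the flask to the C1 ethylene ketal of the target, (4R,5R,6S,8R,9R,10S)-13-acetoxy-4,5-epoxy-1,1-(ethylenedioxy)-9-hydroxy-8-(methacryloyloxy)germacr-7(11)-en-12,6-olide F3. Pyridinium p-toluenesulfonate in wet acetone at room temperature then frees the ketone to give 21.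

Step 5 (aldol). The 9,10-anti sense is reliable, but the facial selectivity against the α-acyloxy stereocentre (8,9-syn needed) is not certain. The fallback replaces substrate control by reagent control; it sets out from 9 and comes back at 12. Brown crotylboration of 9 with (E)-crotyl-B(Ipc)2 (the Ipc antipode that gives the 5R adduct, THF, −78 °C, ethanolamine work-up) gives the anti homoallylic alcohol methyl (2Z,4S,5R,6R)-2-(acetoxymethyl)-5-hydroxy-3-iodo-4-(methacryloyloxy)-6-methylocta-2,7-dienoate F4. Wacker oxidation of its terminal vinyl group (PdCl2, CuCl, O2, DMF/H2O) gives the methyl ketone methyl (2Z,4S,5R,6S)-2-(acetoxymethyl)-5-hydroxy-3-iodo-4-(methacryloyloxy)-6-methyl-7-oxooct-2-enoate F5. Enolisation on the methyl side (Cy2BCl, Et3N) and trapping with N,N-dimethylmethyleneiminium iodide gives the Mannich base methyl (2Z,4S,5R,6S)-2-(acetoxymethyl)-9-(dimethylamino)-5-hydroxy-3-iodo-4-(methacryloyloxy)-6-methyl-7-oxonon-2-enoate F6. Quaternisation with MeI and elimination with NaHCO3 give 12.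

Step 2 (iodo-hydroxymethylation). This is an untested extension, and both the reactivity of a β-substituted ynoate and the Z geometry depend on the alkoxide-directed delivery. The fallback builds the same alkene by stereospecific anti addition followed by cross-coupling; it sets out from 3 and comes back at 6. IBr (CH2Cl2, −40 → 0 °C) adds anti across the ynoate, bromine going to C7, to give methyl (2E,4S)-3-bromo-4-hydroxy-2-iodo-5,5-dimethoxypent-2-enoate F7, in which the C7 halogen is already cis to CO2Me. Stille coupling of the more reactive C–I bond with tributyl(hydroxymethyl)stannane (Pd2(dba)3, AsPh3, CuI, N-methylpyrrolidone, rt) gives, with retention, methyl (2Z,4S)-3-bromo-4-hydroxy-2-(hydroxymethyl)-5,5-dimethoxypent-2-enoate F8. Copper-catalysed halogen exchange (NaI, CuI, trans-N,N'-dimethylcyclohexane-1,2-diamine, dioxane, 100 °C) converts F8 into 6.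

## Further compounds

F1 | step 10 | methyl (2Z,4S,5R,6S)-2-(acetoxymethyl)-5-hydroxy-6-(2-{2-[(2R,3R)-3-(hydroxymethyl)-2-methyloxiran-2-yl]ethyl}-1,3-dioxolan-2-yl)-3-iodo-4-(methacryloyloxy)hept-2-enoate | OC[C@H]1O[C@]1(C)CCC1(OCCO1)[C@@H](C)[C@@H](O)[C@H](OC(=O)C(C)=C)/C(I)=C(\COC(C)=O)C(=O)OC
F2 | step 10 | methyl (2Z,4S,5R,6S)-2-(acetoxymethyl)-6-(2-{2-[(2R,3S)-3-formyl-2-methyloxiran-2-yl]ethyl}-1,3-dioxolan-2-yl)-5-hydroxy-3-iodo-4-(methacryloyloxy)hept-2-enoate | O=C[C@H]1O[C@]1(C)CCC1(OCCO1)[C@@H](C)[C@@H](O)[C@H](OC(=O)C(C)=C)/C(I)=C(\COC(C)=O)C(=O)OC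
F3 | step 10 | (4R,5R,6S,8R,9R,10S)-13-acetoxy-4,5-epoxy-1,1-(ethylenedioxy)-9-hydroxy-8-(methacryloyloxy)germacr-7(11)-en-12,6-olide | C=C(C)C(=O)O[C@@H]1C2=C(COC(C)=O)C(=O)O[C@@H]2[C@H]2O[C@]2(C)CCC2(OCCO2)[C@@H](C)[C@H]1O
F4 | step 5 | methyl (2Z,4S,5R,6R)-2-(acetoxymethyl)-5-hydroxy-3-iodo-4-(methacryloyloxy)-6-methylocta-2,7-dienoate | C=C[C@@H](C)[C@@H](O)[C@H](OC(=O)C(C)=C)/C(I)=C(\COC(C)=O)C(=O)OC
F5 | step 5 | methyl (2Z,4S,5R,6S)-2-(acetoxymethyl)-5-hydroxy-3-iodo-4-(methacryloyloxy)-6-methyl-7-oxooct-2-enoate | CC(=O)[C@@H](C)[C@@H](O)[C@H](OC(=O)C(C)=C)/C(I)=C(\COC(C)=O)C(=O)OC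
F6 | step 5 | methyl (2Z,4S,5R,6S)-2-(acetoxymethyl)-9-(dimethylamino)-5-hydroxy-3-iodo-4-(methacryloyloxy)-6-methyl-7-oxonon-2-enoate | CN(C)CCC(=O)[C@@H](C)[C@@H](O)[C@H](OC(=O)C(C)=C)/C(I)=C(\COC(C)=O)C(=O)OC
F7 | step 2 | methyl (2E,4S)-3-bromo-4-hydroxy-2-iodo-5,5-dimethoxypent-2-enoate | COC(OC)[C@H](O)/C(Br)=C(\I)C(=O)OC
F8 | step 2 | methyl (2Z,4S)-3-bromo-4-hydroxy-2-(hydroxymethyl)-5,5-dimethoxypent-2-enoate | COC(OC)[C@H](O)/C(Br)=C(\CO)C(=O)OC
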